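Two questions stood before me about this flask: how much J and how much L it holds at the end.

G 0.25 M; Z 0.92 mol%; time 15 d

    D → J (k1 = 7.78 × 10⁻⁵ /s)
    G → L (k2 = 4.35 × 10⁻⁶ /s)
    G + Z → Z + D (k3 = 0.110 /M/s)

- how much J there is at 15 d, in percent of the G charged
- how much L there is at 15 d, in percent of the G charged

The catalysed step gives Z back, so I held Z at its charge. G then falls in a pseudo-first-order way by both routes, with a catalysed constant of

catalysed constant = rate constant × G charged × Z loading = 2.53 × 10⁻⁴ /s

I first pictured two extremes. With Z struck from the flask, L takes nearly all of the charge by 15 d. With the catalysed route standing by itself, L takes a fraction 0, and G passes through D to J. The real flask had to lie between these, close to the second, since 2.53 × 10⁻⁴ /s is far larger than the uncatalysed 4.35 × 10⁻⁶ /s. Both routes are first order in G, so their ratio stays the same as G falls, and the leak share, the fraction of the G charged that ends as L, is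

leak share = uncatalysed constant / (uncatalysed + catalysed constant) = 1.69 %

The time of 15 d is far longer than the half-life of G, 0.748 h, and that of D, 0.10 d. So I committed to 1.69 % of L and 98.3 % of J.

The forecast gave 98.3 % of J and 1.69 % of L, holding the time “far longer than the lifetimes of both G and D”, and my figures matched it.

The flask gave 98.3 % of J and 1.69 % of L. It held 0.00589 % of D as early as 1.50 d. For the neighbour flask with 0.23 mol% of Z, the leak share comes to 6.43 %, and that flask held 6.43 % of L at 15.0 d.

All constants stand for no real mixture, and the outcome is calculated.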